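**Plan**
Retrosynthesis cuts the C7=C8 enal bond (Wittig), then both aryl–oxygen bonds of the dioxane, C5–O(C7') and C4–O(C8'), in one aryne step; the side-chain fragment is cut further at C8'–O (SN2 by tert-butylperoxide) and at C7'–C8' (vinyl Grignard on MOM-vanillin).
Enabling feature: ring A carries the dioxane oxygens O5 and O4 on adjacent carbons C5 and C4 beside the C3 methoxy group, the pattern left when a 3-methoxyaryne (C4≡C5) takes up a nucleophilic oxygen at C5 and an electrophilic oxygen at C4.
Forward: the aryne precursor 6 is made from 5-bromovanillin and the β-hydroxy peroxide 16 from vanillin; the dioxane ring, the only ring built, closes in step 11; acid deprotection and a Wittig reaction finish the chain.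
Stereochemistry: a Sharpless kinetic resolution sets C7' (S) and C8' (R) as the erythro epoxy alcohol; the peroxide SN2 inverts C8' to S (threo); the key step breaks neither C7'–O nor C8'–O, so the trans ring follows; the stabilised ylide gives the E enal.

Key step: step 11

Remark: lignan numbering is used (ring A: C1 side chain, C3 OMe, C4 oxygen bonded to C8', C5 oxygen bonded to C7'). Silicon is placed on C5 and triflate on C4; this arrangement releases the same C4≡C5 aryne as the reverse one and is reached in two steps from 5-bromovanillin, which is taken as purchased, as are vanillin and anhydrous tert-butyl hydroperoxide in decane.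

**Route**

Step 1
Reactants: 1 5-bromovanillin (3-bromo-4-hydroxy-5-methoxybenzaldehyde)
Product: 2 2-bromo-4-(1,3-dioxolan-2-yl)-6-methoxyphenol
Conditions: HOCH2CH2OH, p-TsOH (cat.), toluene, reflux, Dean–Stark; Et3N quench
Reagents that add atoms: ethylene glycol, OCCO
Why: Acid-catalysed acetalisation with azeotropic removal of water masks the aldehyde against the organolithium of step 2 and leaves the phenol free.

Step 2
Reactants: 2 2-bromo-4-(1,3-dioxolan-2-yl)-6-methoxyphenol
Product: 6 4-(1,3-dioxolan-2-yl)-2-methoxy-6-(trimethylsilyl)phenyl trifluoromethanesulfonate, via aryl trimethylsilyl ether 3 (not isolated), via aryllithium 4 (not isolated), via lithium silylphenolate 5 (not isolated)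
Conditions: HMDS, THF, reflux, then evaporation; n-BuLi, THF, −78 °C; Tf2O, −78 °C to rt
Reagents that add atoms: hexamethyldisilazane, C[Si](C)(C)N[Si](C)(C)C; trifluoromethanesulfonic anhydride, O=S(=O)(OS(=O)(=O)C(F)(F)F)C(F)(F)F
Why: O-silylation, bromine–lithium exchange and retro-Brook (O to C) silyl shift give the ortho-silyl phenolate, which is trapped as the triflate (the standard route to ortho-silylaryl triflates), so that silicon sits on C5 and triflate on C4.

Step 3
Reactants: 7 vanillin
Product: 8 3-methoxy-4-(methoxymethoxy)benzaldehyde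
Conditions: MOMCl, iPr2NEt, CH2Cl2, 0 °C to rt
Reagents that add atoms: chloromethyl methyl ether, COCCl
Why: O-alkylation of the phenol gives a MOM ether that is inert to Grignard reagents, alkoxides and fluoride and is removed by acid at the end.

Step 4
Reactants: 8 3-methoxy-4-(methoxymethoxy)benzaldehyde
Product: 9 rac-1-[3-methoxy-4-(methoxymethoxy)phenyl]prop-2-en-1-ol
Conditions: CH2=CHMgBr, THF, −78 to 0 °C; aq. NH4Cl
Reagents that add atoms: vinylmagnesium bromide, C=C[Mg]Br
Why: Grignard 1,2-addition forms the C7'–C8' bond and gives the racemic secondary allylic alcohol needed for the resolution.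

Step 5
Reactants: 9 rac-1-[3-methoxy-4-(methoxymethoxy)phenyl]prop-2-en-1-ol
Product: 10 (S)-[3-methoxy-4-(methoxymethoxy)phenyl][(2R)-oxiran-2-yl]methanol
Conditions: Ti(OiPr)4 (0.2 equiv), L-(+)-DIPT (0.3 equiv), t-BuOOH (0.6 equiv, decane), 4 Å MS, CH2Cl2, −20 °C
Reagents that add atoms: tert-butyl hydroperoxide, CC(C)(C)OO
Why: Sharpless kinetic resolution: with L-(+)-DIPT the (R)-alcohol is epoxidised much faster than the (S)-alcohol and on the face that gives the erythro epoxy alcohol, so the tartrate sets both C7' (S) and C8' (R) while the (S)-alcohol stays behind.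

Step 6
Reactants: 10 (S)-[3-methoxy-4-(methoxymethoxy)phenyl][(2R)-oxiran-2-yl]methanol
Product: 11 tert-butyl{(S)-[3-methoxy-4-(methoxymethoxy)phenyl][(2R)-oxiran-2-yl]methoxy}dimethylsilane
Conditions: TBSCl, imidazole, DMF, 0 °C to rt
Reagents that add atoms: tert-butyldimethylsilyl chloride, CC(C)(C)[Si](C)(C)Cl
Why: Silylation of the secondary alcohol under mild base blocks O7' (and any Payne rearrangement) with a group that fluoride removes later without touching a peroxide.

Step 7
Reactants: 11 tert-butyl{(S)-[3-methoxy-4-(methoxymethoxy)phenyl][(2R)-oxiran-2-yl]methoxy}dimethylsilane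
Product: 12 (2R,3S)-3-(tert-butyldimethylsilyloxy)-3-[3-methoxy-4-(methoxymethoxy)phenyl]propane-1,2-diol
Conditions: rac-(salen)Co(OAc) (2 mol %), H2O (3 equiv), THF, rt
Reagents that add atoms: water, O
Why: Cobalt-salen-catalysed hydrolytic opening of a terminal epoxide (Jacobsen type; salen = N,N'-bis(3,5-di-tert-butylsalicylidene)cyclohexane-1,2-diaminate, trivalent cobalt) adds water at the terminal carbon under neutral conditions, so the C8'–O bond keeps its configuration and the neighbouring silyl ether cannot migrate as it would under alkoxide; the racemic catalyst suffices because the epoxide is already one stereoisomer.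

Step 8
Reactants: 12 (2R,3S)-3-(tert-butyldimethylsilyloxy)-3-[3-methoxy-4-(methoxymethoxy)phenyl]propane-1,2-diol
Product: 13 (1S,2R)-1-(tert-butyldimethylsilyloxy)-3-(methoxymethoxy)-1-[3-methoxy-4-(methoxymethoxy)phenyl]propan-2-ol
Conditions: MOMCl (1.1 equiv), iPr2NEt, CH2Cl2, −20 to 0 °C
Reagents that add atoms: chloromethyl methyl ether, COCCl
Why: Selective etherification: the unhindered primary hydroxyl should be alkylated well before the secondary one flanked by the silyloxy(aryl)methyl group, and the amine base is too weak to cause silyl migration.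

Step 9
Reactants: 13 (1S,2R)-1-(tert-butyldimethylsilyloxy)-3-(methoxymethoxy)-1-[3-methoxy-4-(methoxymethoxy)phenyl]propan-2-ol
Product: 15 tert-butyl{(1S,2S)-2-(tert-butylperoxy)-3-(methoxymethoxy)-1-[3-methoxy-4-(methoxymethoxy)phenyl]propoxy}dimethylsilane, via secondary triflate 14 (not isolated)
Conditions: Tf2O, 2,6-lutidine, CH2Cl2, −78 °C; then t-BuOOH/KOtBu (4 equiv, premixed), THF, −78 to 0 °C
Reagents that add atoms: tert-butyl hydroperoxide, CC(C)(C)OO
Why: Sulfonylation followed by SN2 displacement of the secondary triflate by the α-effect nucleophile tert-butylperoxide, a known way to dialkyl peroxides from alkyl triflates, inverts C8' from R to S and so converts the erythro into the threo series.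

Step 10
Reactants: 15 tert-butyl{(1S,2S)-2-(tert-butylperoxy)-3-(methoxymethoxy)-1-[3-methoxy-4-(methoxymethoxy)phenyl]propoxy}dimethylsilane
Product: 16 (1S,2S)-2-(tert-butylperoxy)-3-(methoxymethoxy)-1-[3-methoxy-4-(methoxymethoxy)phenyl]propan-1-ol
Conditions: TBAF, AcOH (1:1), THF, 0 °C to rt
Reagents that add atoms: none
Why: Fluoride desilylation frees O7'; acetic acid keeps the β-peroxy alcohol protonated so that no alkoxide-driven fragmentation can start, and the dialkyl peroxide and MOM ethers are inert to fluoride.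

Step 11
Reactants: 16 (1S,2S)-2-(tert-butylperoxy)-3-(methoxymethoxy)-1-[3-methoxy-4-(methoxymethoxy)phenyl]propan-1-ol; 6 4-(1,3-dioxolan-2-yl)-2-methoxy-6-(trimethylsilyl)phenyl trifluoromethanesulfonate
Product: 20 2-{(2S,3S)-5-methoxy-3-[(methoxymethoxy)methyl]-2-[3-methoxy-4-(methoxymethoxy)phenyl]-2,3-dihydro-1,4-benzodioxin-7-yl}-1,3-dioxolane, via potassium alkoxide 17 (not isolated), via aryne 18 (not isolated), via aryl anion 19 (not isolated)
Conditions: KH (1.05 equiv), THF, 0 °C, 10 min; then 6 (2 equiv), CsF (4 equiv), 18-crown-6, THF, 0 °C to rt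
Reagents that add atoms: none
Why: Proposed new method: fluoride removes the trimethylsilyl group of 6 and expels triflate to give aryne 18, the potassium alkoxide 17 adds to the aryne carbon remote from the methoxy group (C5), and the resulting aryl anion 19 at C4 attacks the peroxide oxygen bound to C8' and expels tert-butoxide, so that C5–O and C4–O form in one operation. The closest known reactions are the insertion of arynes into nucleophile–electrophile pairs (for example phenoxide addition followed by intramolecular acyl trapping, which gives xanthones) and ether formation from aryllithium or aryl Grignard reagents and dialkyl peroxides. The dioxane ring closes by a 6-exo-tet substitution at oxygen, which allows the collinear C4···O–O arrangement, whereas attack at the tert-butyl-bearing oxygen would need an endo transition state and is also shielded by the tert-butyl group. No stereocentre is created and neither the C7'–O nor the C8'–O bond is broken, so the (7'S,8'S) threo precursor should give the trans ring directly. The step needs regioselective addition to the aryne, which the C3 methoxy group secures by distorting the triple bond and stabilising negative charge at C4, and it needs the aryl anion to reach the peroxide before a proton, which the strictly aprotic medium (KH releases only H2) and the six-membered geometry are meant to secure.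

Step 12
Reactants: 20 2-{(2S,3S)-5-methoxy-3-[(methoxymethoxy)methyl]-2-[3-methoxy-4-(methoxymethoxy)phenyl]-2,3-dihydro-1,4-benzodioxin-7-yl}-1,3-dioxolane
Product: 21 (2S,3S)-2-(4-hydroxy-3-methoxyphenyl)-3-(hydroxymethyl)-5-methoxy-2,3-dihydro-1,4-benzodioxine-7-carbaldehyde
Conditions: aq. HCl (3 M), THF, 45 °C
Reagents that add atoms: water, O
Why: Acid-catalysed hydrolysis cleaves the dioxolane and both MOM acetals; the aryl ether bonds of the dioxane are stable, and should the benzylic C7'–O bond ionise reversibly it recloses to the thermodynamically preferred trans ring with C8' untouched.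

Step 13
Reactants: 21 (2S,3S)-2-(4-hydroxy-3-methoxyphenyl)-3-(hydroxymethyl)-5-methoxy-2,3-dihydro-1,4-benzodioxine-7-carbaldehyde
Product: 22 (7'S,8'S)-nocomtal, (E)-3-[(2S,3S)-2-(4-hydroxy-3-methoxyphenyl)-3-(hydroxymethyl)-5-methoxy-2,3-dihydro-1,4-benzodioxin-7-yl]prop-2-enal
Conditions: Ph3P=CHCHO (1.3 equiv), THF/toluene, 70 °C
Reagents that add atoms: (triphenylphosphoranylidene)acetaldehyde, O=CC=P(c1ccccc1)(c1ccccc1)c1ccccc1
Why: Wittig olefination with the stabilised formylmethylene ylide gives the E enal and tolerates the free phenol and primary alcohol.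

**Compound list**
1 | 5-bromovanillin (3-bromo-4-hydroxy-5-methoxybenzaldehyde) | COc1cc(C=O)cc(Br)c1O | starting material
2 | 2-bromo-4-(1,3-dioxolan-2-yl)-6-methoxyphenol | COc1cc(C2OCCO2)cc(Br)c1O | intermediate
3 | [2-bromo-4-(1,3-dioxolan-2-yl)-6-methoxyphenoxy]trimethylsilane (formed in the flask) | COc1cc(C2OCCO2)cc(Br)c1O[Si](C)(C)C | intermediate
4 | [5-(1,3-dioxolan-2-yl)-3-methoxy-2-(trimethylsilyloxy)phenyl]lithium (formed in the flask) | COc1cc(C2OCCO2)cc([Li])c1O[Si](C)(C)C | intermediate
5 | lithium 4-(1,3-dioxolan-2-yl)-2-methoxy-6-(trimethylsilyl)phenolate (formed in the flask) | COc1cc(C2OCCO2)cc([Si](C)(C)C)c1[O-].[Li+] | intermediate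
6 | 4-(1,3-dioxolan-2-yl)-2-methoxy-6-(trimethylsilyl)phenyl trifluoromethanesulfonate | COc1cc(C2OCCO2)cc([Si](C)(C)C)c1OS(=O)(=O)C(F)(F)F | intermediate
7 | vanillin | COc1cc(C=O)ccc1O | starting material
8 | 3-methoxy-4-(methoxymethoxy)benzaldehyde | COCOc1ccc(C=O)cc1OC | intermediate
9 | rac-1-[3-methoxy-4-(methoxymethoxy)phenyl]prop-2-en-1-ol | COCOc1ccc(cc1OC)C(O)C=C | intermediate
10 | (S)-[3-methoxy-4-(methoxymethoxy)phenyl][(2R)-oxiran-2-yl]methanol (erythro) | COCOc1ccc(cc1OC)[C@H](O)[C@H]1CO1 | intermediate
11 | tert-butyl{(S)-[3-methoxy-4-(methoxymethoxy)phenyl][(2R)-oxiran-2-yl]methoxy}dimethylsilane | COCOc1ccc(cc1OC)[C@H](O[Si](C)(C)C(C)(C)C)[C@H]1CO1 | intermediate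
12 | (2R,3S)-3-(tert-butyldimethylsilyloxy)-3-[3-methoxy-4-(methoxymethoxy)phenyl]propane-1,2-diol | COCOc1ccc(cc1OC)[C@H](O[Si](C)(C)C(C)(C)C)[C@H](O)CO | intermediate
13 | (1S,2R)-1-(tert-butyldimethylsilyloxy)-3-(methoxymethoxy)-1-[3-methoxy-4-(methoxymethoxy)phenyl]propan-2-ol | COCOc1ccc(cc1OC)[C@H](O[Si](C)(C)C(C)(C)C)[C@H](O)COCOC | intermediate
14 | (1S,2R)-1-(tert-butyldimethylsilyloxy)-3-(methoxymethoxy)-1-[3-methoxy-4-(methoxymethoxy)phenyl]propan-2-yl trifluoromethanesulfonate (formed in the flask) | COCOc1ccc(cc1OC)[C@H](O[Si](C)(C)C(C)(C)C)[C@H](OS(=O)(=O)C(F)(F)F)COCOC | intermediate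
15 | tert-butyl{(1S,2S)-2-(tert-butylperoxy)-3-(methoxymethoxy)-1-[3-methoxy-4-(methoxymethoxy)phenyl]propoxy}dimethylsilane | COCOc1ccc(cc1OC)[C@H](O[Si](C)(C)C(C)(C)C)[C@@H](OOC(C)(C)C)COCOC | intermediate
16 | (1S,2S)-2-(tert-butylperoxy)-3-(methoxymethoxy)-1-[3-methoxy-4-(methoxymethoxy)phenyl]propan-1-ol | COCOc1ccc(cc1OC)[C@H](O)[C@@H](OOC(C)(C)C)COCOC | intermediate
17 | potassium (1S,2S)-2-(tert-butylperoxy)-3-(methoxymethoxy)-1-[3-methoxy-4-(methoxymethoxy)phenyl]propan-1-olate (formed in the flask) | COCOc1ccc(cc1OC)[C@H]([O-])[C@@H](OOC(C)(C)C)COCOC.[K+] | intermediate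
18 | 5-(1,3-dioxolan-2-yl)-3-methoxybenzyne (formed in the flask) | COC1=CC(C2OCCO2)=CC#C1 | intermediate
19 | potassium 2-{(1S,2S)-2-(tert-butylperoxy)-3-(methoxymethoxy)-1-[3-methoxy-4-(methoxymethoxy)phenyl]propoxy}-4-(1,3-dioxolan-2-yl)-6-methoxybenzen-1-ide (formed in the flask) | COCOc1ccc(cc1OC)[C@H](Oc1cc(cc(OC)[c-]1)C1OCCO1)[C@@H](OOC(C)(C)C)COCOC.[K+] | intermediate
20 | 2-{(2S,3S)-5-methoxy-3-[(methoxymethoxy)methyl]-2-[3-methoxy-4-(methoxymethoxy)phenyl]-2,3-dihydro-1,4-benzodioxin-7-yl}-1,3-dioxolane (trans) | COCOc1ccc(cc1OC)[C@@H]2Oc3cc(cc(OC)c3O[C@H]2COCOC)C1OCCO1 | intermediate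
21 | (2S,3S)-2-(4-hydroxy-3-methoxyphenyl)-3-(hydroxymethyl)-5-methoxy-2,3-dihydro-1,4-benzodioxine-7-carbaldehyde | COc1cc(ccc1O)[C@@H]2Oc3cc(C=O)cc(OC)c3O[C@H]2CO | intermediate
22 | (7'S,8'S)-nocomtal, (E)-3-[(2S,3S)-2-(4-hydroxy-3-methoxyphenyl)-3-(hydroxymethyl)-5-methoxy-2,3-dihydro-1,4-benzodioxin-7-yl]prop-2-enal | COc1cc([C@@H]2Oc3cc(/C=C/C=O)cc(OC)c3O[C@H]2CO)ccc1O | target

**Count**
Total steps: 13. Longest linear sequence: 11 steps (vanillin 7 to 22, steps 3–13); the aryne precursor 6 takes 2 steps from 1.

**Steps most likely to fail**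

Step 11 (proposed new method). The aryl anion may be protonated before it reaches the peroxide oxygen, the β-peroxy alkoxide may fragment (Grob-type C7'–C8' cleavage) before it meets the aryne, or the aryne may be consumed by the tert-butoxide that the step releases. The fallback uses known chemistry, sets out from alcohol 13 and bromophenol 2, and returns at compound 20. A Mitsunobu etherification of 13 with 2 (PPh3, DIAD, THF) inverts C8' and should give the (7'S,8'S) aryl ether F1. TBAF then frees O7' to give the bromo alcohol F2. An intramolecular palladium-catalysed C–O coupling (Pd(OAc)2, 2-(di-tert-butylphosphino)-1,1'-binaphthyl, Cs2CO3, toluene, 80 °C) joins O7' to C5 and closes the same dioxane ring, giving 20.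

Step 9. Ionisation of the triflate with 1,2-shift of the electron-rich aryl group (semipinacol type), participation by the neighbouring MOM ether, or E2 elimination may outrun the SN2 substitution. The fallback sets out from epoxy alcohol 10 and returns at compound 16; it runs the substitution on a ring-locked substrate without a MOM group at C9'. Cobalt-salen-catalysed hydrolysis of 10 gives the erythro triol F3. tBu2Si(OTf)2 with 2,6-lutidine ties O7' and O9' into the six-membered silylene alcohol F4, in which aryl and hydroxyl are both equatorial and gauche, so the aryl group cannot migrate. Tf2O and pyridine give the silylene triflate F5, and t-BuOOH/KOtBu displaces it with inversion to the silylene peroxide F6. HF·pyridine removes the silylene to give the peroxy diol F7, and MOMCl (1 equiv) with iPr2NEt at −20 °C protects the primary hydroxyl to give 16.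

Step 5. The titanium-mediated epoxidation of the monosubstituted alkene may be slow, and the Lewis acid may ionise the electron-rich benzylic allylic alcohol (allylic transposition, loss of enantiomeric purity). The fallback sets out from racemic 9 and returns at diol 12 without titanium. Lipase-catalysed acylation (Candida antarctica lipase B, vinyl acetate, hexane) should, by the usual preference of lipases for secondary alcohols, acylate the (R)-enantiomer to the (R)-acetate F8. Methanolysis (K2CO3, MeOH) gives the (R)-allylic alcohol F9, and TBSCl with imidazole gives the (R)-allyl silyl ether F10. Dihydroxylation (OsO4 cat., NMO, acetone/water) is expected to occur anti to the allylic silyloxy group, the usual sense for allylic ethers, and to give the erythro diol 12.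

**Further compounds**
F1 | step 11 | tert-butyl{(1S,2S)-2-[2-bromo-4-(1,3-dioxolan-2-yl)-6-methoxyphenoxy]-3-(methoxymethoxy)-1-[3-methoxy-4-(methoxymethoxy)phenyl]propoxy}dimethylsilane | COCOc1ccc(cc1OC)[C@H](O[Si](C)(C)C(C)(C)C)[C@@H](Oc1c(Br)cc(cc1OC)C1OCCO1)COCOC
F2 | step 11 | (1S,2S)-2-[2-bromo-4-(1,3-dioxolan-2-yl)-6-methoxyphenoxy]-3-(methoxymethoxy)-1-[3-methoxy-4-(methoxymethoxy)phenyl]propan-1-ol | COCOc1ccc(cc1OC)[C@H](O)[C@@H](Oc1c(Br)cc(cc1OC)C1OCCO1)COCOC
F3 | step 9 | (1S,2R)-1-[3-methoxy-4-(methoxymethoxy)phenyl]propane-1,2,3-triol | COCOc1ccc(cc1OC)[C@H](O)[C@H](O)CO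
F4 | step 9 | (4S,5R)-2,2-di-tert-butyl-4-[3-methoxy-4-(methoxymethoxy)phenyl]-1,3,2-dioxasilinan-5-ol | COCOc1ccc(cc1OC)[C@@H]1O[Si](C(C)(C)C)(C(C)(C)C)OC[C@H]1O
F5 | step 9 | (4S,5R)-2,2-di-tert-butyl-4-[3-methoxy-4-(methoxymethoxy)phenyl]-1,3,2-dioxasilinan-5-yl trifluoromethanesulfonate | COCOc1ccc(cc1OC)[C@@H]1O[Si](C(C)(C)C)(C(C)(C)C)OC[C@H]1OS(=O)(=O)C(F)(F)F
F6 | step 9 | (4S,5S)-5-(tert-butylperoxy)-2,2-di-tert-butyl-4-[3-methoxy-4-(methoxymethoxy)phenyl]-1,3,2-dioxasilinane | COCOc1ccc(cc1OC)[C@@H]1O[Si](C(C)(C)C)(C(C)(C)C)OC[C@@H]1OOC(C)(C)C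
F7 | step 9 | (1S,2S)-2-(tert-butylperoxy)-1-[3-methoxy-4-(methoxymethoxy)phenyl]propane-1,3-diol | COCOc1ccc(cc1OC)[C@H](O)[C@@H](OOC(C)(C)C)CO
F8 | step 5 | (R)-1-[3-methoxy-4-(methoxymethoxy)phenyl]prop-2-en-1-yl acetate | COCOc1ccc(cc1OC)[C@H](OC(C)=O)C=C
F9 | step 5 | (R)-1-[3-methoxy-4-(methoxymethoxy)phenyl]prop-2-en-1-ol | COCOc1ccc(cc1OC)[C@H](O)C=C
F10 | step 5 | tert-butyl{[(R)-1-[3-methoxy-4-(methoxymethoxy)phenyl]prop-2-en-1-yl]oxy}dimethylsilane | COCOc1ccc(cc1OC)[C@H](O[Si](C)(C)C(C)(C)C)C=C
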